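**Retrosynthetic overview**
- Structural feature: each six-membered end ring carries a trans C3,C4-diol in which the C4 carbinol is allylic to the tetrasubstituted C5=C6 alkene, and that alkene is conjugated to the C7≡C8 alkyne.
- Disconnection 1: C11=C12 and C11'=C12' by a double Wittig olefination of one C15 phosphonium salt (used twice) with the central C10 dialdehyde.
- Disconnection 2: the C4–O bond with the C5=C6 alkene comes from a suprafacial 1,3-hydroxyl shift of a C6 tertiary alkynyl carbinol with a C4=C5 alkene; its C6 stereocentre is transient and absent from the target.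
- Disconnection 3: C6–C7 by addition of the acetylide of silylated (E)-3-methylpent-2-en-4-yn-1-ol to the silyl ether of (S)-4-hydroxy-2,6,6-trimethylcyclohex-2-enone, made from ketoisophorone.
- Rings: no ring is formed; both cyclohexene rings are bought intact as ketoisophorone.

Key step: step 5

Assumption: carotenoid numbering is used for atoms (ring C1 to C6, chain C7 to C15, primes for the second half), and an S-selective ketoreductase that reduces only the unhindered carbonyl of ketoisophorone is taken from a commercial enzyme panel.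

**Step 1**
Reactants: 1 ketoisophorone (2,6,6-trimethylcyclohex-2-ene-1,4-dione)
Product: 2 (S)-4-hydroxy-2,6,6-trimethylcyclohex-2-en-1-one
Conditions: S-selective ketoreductase (isolated enzyme), NADP+ (cat.), i-PrOH, phosphate buffer pH 7, 30 °C
Reagents that add atoms: none
Why: Enzymatic asymmetric carbonyl reduction with isopropanol as hydride source should reach only the carbonyl flanked by CH and CH2, because the other one lies between the quaternary carbon and the methyl-bearing alkene carbon; the enzyme's facial preference sets the later C3 stereocentre, and an isolated ketoreductase leaves the alkene alone.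

**Step 2**
Reactants: 2 (S)-4-hydroxy-2,6,6-trimethylcyclohex-2-en-1-one
Product: 3 (S)-4-(tert-butyldimethylsilyloxy)-2,6,6-trimethylcyclohex-2-en-1-one
Conditions: TBSCl, imidazole, DMF, rt
Reagents that add atoms: tert-butyldimethylsilyl chloride, CC(C)(C)[Si](C)(C)Cl
Why: Standard silylation of a secondary allylic alcohol, which removes the acidic proton before the acetylide addition and installs the bulky group that later biases the ring conformation; the stereocentre is not touched.

**Step 3**
Reactants: 4 (E)-3-methylpent-2-en-4-yn-1-ol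
Product: 5 (E)-1-(tert-butyldimethylsilyloxy)-3-methylpent-2-en-4-yne
Conditions: TBSCl, imidazole, DMF, 0 °C → rt
Reagents that add atoms: tert-butyldimethylsilyl chloride, CC(C)(C)[Si](C)(C)Cl
Why: Standard silylation of a primary allylic alcohol; the terminal alkyne C–H and the E alkene (the later C9=C10) are unaffected.

**Step 4**
Reactants: 5 (E)-1-(tert-butyldimethylsilyloxy)-3-methylpent-2-en-4-yne; 3 (S)-4-(tert-butyldimethylsilyloxy)-2,6,6-trimethylcyclohex-2-en-1-one
Product: 8 (1S,4S)-4-(tert-butyldimethylsilyloxy)-1-[(E)-5-(tert-butyldimethylsilyloxy)-3-methylpent-3-en-1-ynyl]-2,6,6-trimethylcyclohex-2-en-1-ol (C6 carbinol; hydroxyl trans to the ring silyloxy group), via lithium acetylide 6 (not isolated), via lithium alkoxide 7 (not isolated)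
Conditions: n-BuLi, THF, −78 °C; then 3, −78 → −20 °C; H2O
Reagents that add atoms: none
Why: 1,2-addition of a lithium acetylide to an enone carbonyl that has no α-hydrogen; in the half-chair with the C3 silyloxy group pseudoequatorial one C1 methyl is axial, and axial entry of the slim acetylide on the face away from that methyl should place the new C6 hydroxyl trans to the C3 silyloxy group.

**Step 5**
Reactants: 8 (1S,4S)-4-(tert-butyldimethylsilyloxy)-1-[(E)-5-(tert-butyldimethylsilyloxy)-3-methylpent-3-en-1-ynyl]-2,6,6-trimethylcyclohex-2-en-1-ol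
Product: 10 trimethylsilyl ether of (1S,6S)-6-(tert-butyldimethylsilyloxy)-3-[(E)-5-(tert-butyldimethylsilyloxy)-3-methylpent-3-en-1-ynyl]-2,4,4-trimethylcyclohex-2-en-1-ol (C4-OSiMe3 trans to C3-OTBS; 3S,4S in carotenoid numbering), via free C4 alcohol 9 (not isolated)
Conditions: O3ReOSiPh3 (5 mol %), BSA (1.5 equiv), Et2O, −50 → −20 °C; then Et3N
Reagents that add atoms: N,O-bis(trimethylsilyl)acetamide, CC(=N[Si](C)(C)C)O[Si](C)(C)C
Why: The C6 carbinol should exchange onto heptavalent rhenium as an allyl perrhenate, which undergoes a [3,3] shift over O–C6–C5=C4 through a six-membered cyclic transition state; the catalyst then releases the secondary alcohol 9, which BSA silylates so that it cannot re-enter the cycle. The closest known reaction type is the oxo-rhenium-catalysed 1,3-transposition of allylic alcohols with in situ silyl trapping of the less hindered isomer. No ring is closed. The one new stereocentre, C4, is controlled by the configuration of the C6 carbinol: inside a cyclohexene the cyclic shift can only deliver oxygen to the ring face it leaves, so O4 should arrive trans to the C3 silyloxy group (3S,4S) while the C6 centre vanishes into the C5=C6 alkene. The step needs the concerted allylic shift to outrun ionisation to an allyl-propargyl cation and oxygen migration towards C8; the substrate favours it because the allylic path relieves the crowded tertiary centre between the gem-dimethyl carbon and the C5 methyl and creates a tetrasubstituted alkene conjugated to the enyne, whereas the propargylic path would need a cyclic transition state across the linear alkyne. Low temperature, the weakly polar ether and immediate silylation should keep the ionic channel down.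

**Step 6**
Reactants: 10 trimethylsilyl ether of the (3S,4S) C15 enyne alcohol
Product: 9 (1S,6S)-6-(tert-butyldimethylsilyloxy)-3-[(E)-5-(tert-butyldimethylsilyloxy)-3-methylpent-3-en-1-ynyl]-2,4,4-trimethylcyclohex-2-en-1-ol (free C4 alcohol)
Conditions: K2CO3 (cat.), MeOH, 0 °C
Reagents that add atoms: none
Why: Base-catalysed methanolysis cleaves a trimethylsilyl ether far faster than the tert-butyldimethylsilyl ethers; a 1,2-silyl shift between O3 and O4 would be harmless, because both oxygens carry the same silyl group after step 7.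

**Step 7**
Reactants: 9 (1S,6S)-6-(tert-butyldimethylsilyloxy)-3-[(E)-5-(tert-butyldimethylsilyloxy)-3-methylpent-3-en-1-ynyl]-2,4,4-trimethylcyclohex-2-en-1-ol
Product: 11 (E)-1-(tert-butyldimethylsilyloxy)-5-[(3S,4S)-3,4-bis(tert-butyldimethylsilyloxy)-2,6,6-trimethylcyclohex-1-enyl]-3-methylpent-2-en-4-yne
Conditions: TBSOTf, 2,6-lutidine, CH2Cl2, −78 → 0 °C
Reagents that add atoms: tert-butyldimethylsilyl trifluoromethanesulfonate, CC(C)(C)[Si](C)(C)OS(=O)(=O)C(F)(F)F
Why: Silylation of a hindered secondary allylic alcohol (between the C3 silyloxy group and the C5 methyl) needs the silyl triflate, and the hindered base keeps the medium from ionising the allylic C4–O bond.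

**Step 8**
Reactants: 11 (E)-1-(tert-butyldimethylsilyloxy)-5-[(3S,4S)-3,4-bis(tert-butyldimethylsilyloxy)-2,6,6-trimethylcyclohex-1-enyl]-3-methylpent-2-en-4-yne
Product: 12 (E)-5-[(3S,4S)-3,4-bis(tert-butyldimethylsilyloxy)-2,6,6-trimethylcyclohex-1-enyl]-3-methylpent-2-en-4-yn-1-ol
Conditions: HF·pyridine, pyridine, THF, 0 °C
Reagents that add atoms: none
Why: Chemoselective desilylation: buffered HF should cleave the unhindered primary allylic silyl ether well before the two flanked secondary ones on the ring.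

**Step 9**
Reactants: 12 (E)-5-[(3S,4S)-3,4-bis(tert-butyldimethylsilyloxy)-2,6,6-trimethylcyclohex-1-enyl]-3-methylpent-2-en-4-yn-1-ol
Product: 13 (E)-1-bromo-5-[(3S,4S)-3,4-bis(tert-butyldimethylsilyloxy)-2,6,6-trimethylcyclohex-1-enyl]-3-methylpent-2-en-4-yne
Conditions: CBr4, PPh3, CH2Cl2, 0 °C
Reagents that add atoms: carbon tetrabromide, BrC(Br)(Br)Br
Why: Appel reaction: bromide displaces the oxyphosphonium group by SN2 at the primary allylic carbon under neutral conditions, so the C9=C10 geometry and the silyl ethers should survive.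

**Step 10**
Reactants: 13 (E)-1-bromo-5-[(3S,4S)-3,4-bis(tert-butyldimethylsilyloxy)-2,6,6-trimethylcyclohex-1-enyl]-3-methylpent-2-en-4-yne
Product: 14 {(E)-5-[(3S,4S)-3,4-bis(tert-butyldimethylsilyloxy)-2,6,6-trimethylcyclohex-1-enyl]-3-methylpent-2-en-4-ynyl}triphenylphosphonium bromide
Conditions: PPh3, EtOAc, rt, dark
Reagents that add atoms: triphenylphosphine, c1ccc(cc1)P(c1ccccc1)c1ccccc1
Why: SN2 quaternisation of triphenylphosphine by a primary allylic bromide; the salt should precipitate from the ester solvent.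

**Step 11**
Reactants: 14 C15 triphenylphosphonium bromide (2.2 equiv); 15 (2E,4E,6E)-2,7-dimethylocta-2,4,6-trienedial
Product: 18 (3S,4S,3'S,4'S)-3,4,3',4'-tetrakis(tert-butyldimethylsilyloxy)-7,8,7',8'-tetradehydro-β,β-carotene as a mixture of E and Z isomers at C11=C12 and C11'=C12', via phosphorus ylide 16 (not isolated), via C25 monoaldehyde 17 (not isolated)
Conditions: NaOMe, MeOH/CH2Cl2, 0 °C → rt, dark, N2
Reagents that add atoms: none
Why: Twofold Wittig olefination: the semistabilised allylic ylide condenses with both formyl groups of the symmetrical dialdehyde to form C11=C12 and C11'=C12'; the geometry of the new bonds is not controlled here and is corrected in step 12, while the existing E alkenes and the stereocentres are untouched.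

**Step 12**
Reactants: 18 tetrasilylated C40 tetrol as the 11,11' E/Z mixture
Product: 19 (all-E)-(3S,4S,3'S,4'S)-3,4,3',4'-tetrakis(tert-butyldimethylsilyloxy)-7,8,7',8'-tetradehydro-β,β-carotene
Conditions: heptane, reflux, N2, dark
Reagents that add atoms: none
Why: Thermal Z to E isomerisation: an 11Z bond is strained by the clash of C10–H with the C13 methyl and should relax to E at about 100 °C, whereas the C9=C10 and C13=C14 bonds do not move at this temperature; iodine is avoided because it would equilibrate C9=C10 beside the alkyne.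

**Step 13**
Reactants: 19 (all-E)-(3S,4S,3'S,4'S)-3,4,3',4'-tetrakis(tert-butyldimethylsilyloxy)-7,8,7',8'-tetradehydro-β,β-carotene
Product: 20 (all-E)-(3S,4S,3'S,4'S)-7,8,7',8'-tetradehydro-β,β-carotene-3,4,3',4'-tetrol (CNP0283832.1)
Conditions: TBAF, AcOH, THF, 0 °C → rt (40 °C if the vicinal silyl ethers lag), dark, N2
Reagents that add atoms: none
Why: Fluoride-driven cleavage of the four silyl ethers through Si–F bond formation; the acetic acid buffer keeps the polyene and the allylic C4 alcohols away from strong base, and no stereocentre is touched.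

**Compound list**
1 | ketoisophorone (2,6,6-trimethylcyclohex-2-ene-1,4-dione) | CC1=CC(=O)CC(C)(C)C1=O | starting material
2 | (S)-4-hydroxy-2,6,6-trimethylcyclohex-2-en-1-one | CC1=C[C@@H](O)CC(C)(C)C1=O | intermediate
3 | (S)-4-(tert-butyldimethylsilyloxy)-2,6,6-trimethylcyclohex-2-en-1-one | CC1=C[C@@H](O[Si](C)(C)C(C)(C)C)CC(C)(C)C1=O | intermediate
4 | (E)-3-methylpent-2-en-4-yn-1-ol | C#C/C(C)=C/CO | starting material
5 | (E)-1-(tert-butyldimethylsilyloxy)-3-methylpent-2-en-4-yne | C#C/C(C)=C/CO[Si](C)(C)C(C)(C)C | intermediate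
6 | lithium acetylide of 5 | [Li]C#C/C(C)=C/CO[Si](C)(C)C(C)(C)C | intermediate
7 | lithium alkoxide of 8 | CC1=C[C@@H](O[Si](C)(C)C(C)(C)C)CC(C)(C)[C@@]1(O[Li])C#C/C(C)=C/CO[Si](C)(C)C(C)(C)C | intermediate
8 | (1S,4S)-4-(tert-butyldimethylsilyloxy)-1-[(E)-5-(tert-butyldimethylsilyloxy)-3-methylpent-3-en-1-ynyl]-2,6,6-trimethylcyclohex-2-en-1-ol | CC1=C[C@@H](O[Si](C)(C)C(C)(C)C)CC(C)(C)[C@@]1(O)C#C/C(C)=C/CO[Si](C)(C)C(C)(C)C | intermediate
9 | (1S,6S)-6-(tert-butyldimethylsilyloxy)-3-[(E)-5-(tert-butyldimethylsilyloxy)-3-methylpent-3-en-1-ynyl]-2,4,4-trimethylcyclohex-2-en-1-ol | CC1=C(C#C/C(C)=C/CO[Si](C)(C)C(C)(C)C)C(C)(C)C[C@H](O[Si](C)(C)C(C)(C)C)[C@H]1O | intermediate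
10 | trimethylsilyl ether of 9 | CC1=C(C#C/C(C)=C/CO[Si](C)(C)C(C)(C)C)C(C)(C)C[C@H](O[Si](C)(C)C(C)(C)C)[C@H]1O[Si](C)(C)C | intermediate
11 | (E)-1-(tert-butyldimethylsilyloxy)-5-[(3S,4S)-3,4-bis(tert-butyldimethylsilyloxy)-2,6,6-trimethylcyclohex-1-enyl]-3-methylpent-2-en-4-yne | CC1=C(C#C/C(C)=C/CO[Si](C)(C)C(C)(C)C)C(C)(C)C[C@H](O[Si](C)(C)C(C)(C)C)[C@H]1O[Si](C)(C)C(C)(C)C | intermediate
12 | (E)-5-[(3S,4S)-3,4-bis(tert-butyldimethylsilyloxy)-2,6,6-trimethylcyclohex-1-enyl]-3-methylpent-2-en-4-yn-1-ol | CC1=C(C#C/C(C)=C/CO)C(C)(C)C[C@H](O[Si](C)(C)C(C)(C)C)[C@H]1O[Si](C)(C)C(C)(C)C | intermediate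
13 | (E)-1-bromo-5-[(3S,4S)-3,4-bis(tert-butyldimethylsilyloxy)-2,6,6-trimethylcyclohex-1-enyl]-3-methylpent-2-en-4-yne | CC1=C(C#C/C(C)=C/CBr)C(C)(C)C[C@H](O[Si](C)(C)C(C)(C)C)[C@H]1O[Si](C)(C)C(C)(C)C | intermediate
14 | {(E)-5-[(3S,4S)-3,4-bis(tert-butyldimethylsilyloxy)-2,6,6-trimethylcyclohex-1-enyl]-3-methylpent-2-en-4-ynyl}triphenylphosphonium bromide | CC1=C(C#C/C(C)=C/C[P+](c2ccccc2)(c2ccccc2)c2ccccc2)C(C)(C)C[C@H](O[Si](C)(C)C(C)(C)C)[C@H]1O[Si](C)(C)C(C)(C)C.[Br-] | intermediate
15 | (2E,4E,6E)-2,7-dimethylocta-2,4,6-trienedial | O=C/C(C)=C/C=C/C=C(C)/C=O | starting material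
16 | phosphorus ylide of 14 | CC1=C(C#C/C(C)=C/C=P(c2ccccc2)(c2ccccc2)c2ccccc2)C(C)(C)C[C@H](O[Si](C)(C)C(C)(C)C)[C@H]1O[Si](C)(C)C(C)(C)C | intermediate
17 | C25 monoaldehyde from the first olefination (E/Z mixture at C11=C12) | CC1=C(C#C/C(C)=C/C=CC(/C)=C/C=C/C=C(C)/C=O)C(C)(C)C[C@H](O[Si](C)(C)C(C)(C)C)[C@H]1O[Si](C)(C)C(C)(C)C | intermediate
18 | (3S,4S,3'S,4'S)-3,4,3',4'-tetrakis(tert-butyldimethylsilyloxy)-7,8,7',8'-tetradehydro-β,β-carotene, E/Z mixture at C11=C12 and C11'=C12' | CC1=C(C#C/C(C)=C/C=CC(/C)=C/C=C/C=C(\C)C=C/C=C(\C)C#CC2=C(C)[C@H](O[Si](C)(C)C(C)(C)C)[C@@H](O[Si](C)(C)C(C)(C)C)CC2(C)C)C(C)(C)C[C@H](O[Si](C)(C)C(C)(C)C)[C@H]1O[Si](C)(C)C(C)(C)C | intermediate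
19 | (all-E)-(3S,4S,3'S,4'S)-3,4,3',4'-tetrakis(tert-butyldimethylsilyloxy)-7,8,7',8'-tetradehydro-β,β-carotene | CC1=C(C#C/C(C)=C/C=C/C(C)=C/C=C/C=C(C)/C=C/C=C(\C)C#CC2=C(C)[C@H](O[Si](C)(C)C(C)(C)C)[C@@H](O[Si](C)(C)C(C)(C)C)CC2(C)C)C(C)(C)C[C@H](O[Si](C)(C)C(C)(C)C)[C@H]1O[Si](C)(C)C(C)(C)C | intermediate
20 | (all-E)-(3S,4S,3'S,4'S)-7,8,7',8'-tetradehydro-β,β-carotene-3,4,3',4'-tetrol (CNP0283832.1) | CC1=C(C#C/C(C)=C/C=C/C(C)=C/C=C/C=C(C)/C=C/C=C(\C)C#CC2=C(C)[C@H](O)[C@@H](O)CC2(C)C)C(C)(C)C[C@H](O)[C@H]1O | target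

**Step count**
Total: 13 steps. Longest linear sequence: 12 steps (steps 1, 2 and 4 to 13, from ketoisophorone 1 to 20).

**Steps most likely to fail**

1. Step 5 (key step). The rhenium ester may ionise to the allyl-propargyl cation before it rearranges, so that oxygen returns to C4 from both faces or moves on to C8, and the transfer of configuration from C6 to C4 is lost. The fallback replaces the redox-neutral shift by an oxidative relay and sets out from 8. Buffered pyridinium chlorochromate [C5H5NH][CrO3Cl] with NaOAc in CH2Cl2 should effect the Babler–Dauben oxidative 1,3-transposition to the enynone (S)-6-(tert-butyldimethylsilyloxy)-3-[(E)-5-(tert-butyldimethylsilyloxy)-3-methylpent-3-en-1-ynyl]-2,4,4-trimethylcyclohex-2-en-1-one F1, in which C6 is no longer a stereocentre. Luche reduction (NaBH4, CeCl3·7H2O, MeOH, −78 °C) should then deliver hydride axially to the conformer with the C3 silyloxy group equatorial and give mainly the trans alcohol; a minor cis epimer could be re-oxidised with MnO2 and recycled. The fallback comes back to the route at 9, before step 7.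

2. Step 4. Facial discrimination at the hindered carbonyl may be weak, so that attack on the face of the axial methyl competes and the C6 epimer forms in quantity. The fallback corrects C4 by inversion after the shift instead of relying on the C6 configuration. It sets out from 3 and 6 as in step 4 and uses the epimeric carbinol (1R,4S)-4-(tert-butyldimethylsilyloxy)-1-[(E)-5-(tert-butyldimethylsilyloxy)-3-methylpent-3-en-1-ynyl]-2,6,6-trimethylcyclohex-2-en-1-ol F2 after its separation from 8. Under the conditions of step 5 the suprafacial shift should give the cis-configured C4 trimethylsilyl ether F3. Methanolysis as in step 6 should give the (3S,4R) cis alcohol F4. A Mitsunobu reaction (4-nitrobenzoic acid, PPh3, diisopropyl azodicarboxylate, THF, 0 °C) should invert C4 by SN2 attack on the ring face opposite to both oxygens and give the trans (3S,4S) 4-nitrobenzoate F5. K2CO3 in MeOH then frees the alcohol, and the fallback comes back to the route at 9.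

3. Step 11. The second olefination may stall at the C25 aldehyde stage, and the product may form as several 11,11' geometric isomers that do not converge cleanly on heating. The fallback changes the olefination reagent class and sets out from 13. A Michaelis–Arbuzov reaction with P(OEt)3 (neat, 110 °C) should give diethyl {(E)-5-[(3S,4S)-3,4-bis(tert-butyldimethylsilyloxy)-2,6,6-trimethylcyclohex-1-enyl]-3-methylpent-2-en-4-ynyl}phosphonate F6. A twofold Horner–Wadsworth–Emmons reaction of F6 with 15 (KOtBu, THF, −30 °C → rt) should form both new alkenes directly as E. The fallback comes back to the route at 19 and bypasses 18 and step 12.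

**Further compounds**
F1 | step 5 | (S)-6-(tert-butyldimethylsilyloxy)-3-[(E)-5-(tert-butyldimethylsilyloxy)-3-methylpent-3-en-1-ynyl]-2,4,4-trimethylcyclohex-2-en-1-one | CC1=C(C#C/C(C)=C/CO[Si](C)(C)C(C)(C)C)C(C)(C)C[C@H](O[Si](C)(C)C(C)(C)C)C1=O
F2 | step 4 | (1R,4S)-4-(tert-butyldimethylsilyloxy)-1-[(E)-5-(tert-butyldimethylsilyloxy)-3-methylpent-3-en-1-ynyl]-2,6,6-trimethylcyclohex-2-en-1-ol | CC1=C[C@@H](O[Si](C)(C)C(C)(C)C)CC(C)(C)[C@]1(O)C#C/C(C)=C/CO[Si](C)(C)C(C)(C)C
F3 | step 4 | trimethylsilyl ether of (1R,6S)-6-(tert-butyldimethylsilyloxy)-3-[(E)-5-(tert-butyldimethylsilyloxy)-3-methylpent-3-en-1-ynyl]-2,4,4-trimethylcyclohex-2-en-1-ol | CC1=C(C#C/C(C)=C/CO[Si](C)(C)C(C)(C)C)C(C)(C)C[C@H](O[Si](C)(C)C(C)(C)C)[C@@H]1O[Si](C)(C)C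
F4 | step 4 | (1R,6S)-6-(tert-butyldimethylsilyloxy)-3-[(E)-5-(tert-butyldimethylsilyloxy)-3-methylpent-3-en-1-ynyl]-2,4,4-trimethylcyclohex-2-en-1-ol | CC1=C(C#C/C(C)=C/CO[Si](C)(C)C(C)(C)C)C(C)(C)C[C@H](O[Si](C)(C)C(C)(C)C)[C@@H]1O
F5 | step 4 | (1S,6S)-6-(tert-butyldimethylsilyloxy)-3-[(E)-5-(tert-butyldimethylsilyloxy)-3-methylpent-3-en-1-ynyl]-2,4,4-trimethylcyclohex-2-en-1-yl 4-nitrobenzoate | CC1=C(C#C/C(C)=C/CO[Si](C)(C)C(C)(C)C)C(C)(C)C[C@H](O[Si](C)(C)C(C)(C)C)[C@H]1OC(=O)c2ccc(cc2)[N+](=O)[O-]
F6 | step 11 | diethyl {(E)-5-[(3S,4S)-3,4-bis(tert-butyldimethylsilyloxy)-2,6,6-trimethylcyclohex-1-enyl]-3-methylpent-2-en-4-ynyl}phosphonate | CC1=C(C#C/C(C)=C/CP(=O)(OCC)OCC)C(C)(C)C[C@H](O[Si](C)(C)C(C)(C)C)[C@H]1O[Si](C)(C)C(C)(C)C
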